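**Strategy.** The route rests on cutting ring A (the ring carrying OAc, Cl and Br) at the C1–C2 bond. It exploits the cis-1,3 relationship between the acetoxy carbon C1 and the C3(CH3)Cl carbon across the C2 methylene. One chloro-Prins operation closes ring A, forms the C1–C2 bond and sets the C1 carbinol and the C3 tertiary chloride together. Its precursor is a fully elaborated ring-B aldehyde: a bromocyclohexane whose quaternary (future spiro) carbon carries the formyl group and a (2R)-2-silyloxy-3-methylbut-3-enyl arm, next to a tertiary acetate. Ring B and its three stereocentres come from an enantiospecific bromonium cyclisation.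

Key step: step 17

Remark on numbering: atom labels follow the spiro[5.5]undecane core of the target. C1 = CH(OAc), C2 = CH2, C3 = C(CH3)Cl, C4 = CHBr, C5 = CH2, C6 = spiro carbon, C7 = C(CH3)2, C8 = CHBr, C9 and C10 = CH2, C11 = C(CH3)OH. Ring A = C1–C6, ring B = C6–C11.

Assumption: isopropenylmagnesium bromide (THF solution) and the L-fructose-derived Shi ketone are taken as purchasable.

Step 1
Reactants: 1 methyl acetoacetate; 2 allyl bromide
Product: 3 methyl 2-acetylpent-4-enoate (racemic)
Conditions: K2CO3, acetone, reflux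
Reagents that add atoms: none
Why: The doubly stabilised enolate is C-alkylated by the allylic bromide (acetoacetic ester alkylation), and the new stereocentre is erased in step 2, so it needs no control.

Step 2
Reactants: 3 methyl 2-acetylpent-4-enoate
Product: 4 methyl (2Z)-2-(prop-2-en-1-yl)-3-{[(trifluoromethyl)sulfonyl]oxy}but-2-enoate
Conditions: NaH, Et2O, 0 °C; then Tf2O, 0 °C
Reagents that add atoms: trifluoromethanesulfonic anhydride, O=S(=O)(OS(=O)(=O)C(F)(F)F)C(F)(F)F
Why: O-sulfonylation of the sodium-chelated enolate (enol triflate formation) should place the triflate cis to the ester, so that the methyl group is cis to the allyl group.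

Step 3
Reactants: 4 methyl (2Z)-2-(prop-2-en-1-yl)-3-{[(trifluoromethyl)sulfonyl]oxy}but-2-enoate; 5 5-bromo-2-methylpent-2-ene
Product: 7 methyl (2Z)-3,7-dimethyl-2-(prop-2-en-1-yl)octa-2,6-dienoate, via Grignard reagent 6 (not isolated)
Conditions: 5, Mg, THF, rt; then 4, Fe(acac)3 (5 mol %), THF/NMP, −30 °C
Reagents that add atoms: none
Why: Iron-catalysed alkyl–alkenyl cross-coupling of the Grignard reagent with the enol triflate (Kochi-type coupling) outruns ester attack at −30 °C and proceeds with retention, which puts the homoprenyl chain cis to the ester carbon (future C1).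

Step 4
Reactants: 7 methyl (2Z)-3,7-dimethyl-2-(prop-2-en-1-yl)octa-2,6-dienoate
Product: 8 methyl (2Z)-5-[(2S)-3,3-dimethyloxiran-2-yl]-3-methyl-2-(prop-2-en-1-yl)pent-2-enoate
Conditions: L-fructose-derived Shi ketone (30 mol %), KHSO5 (Oxone), K2CO3, Bu4NHSO4, MeCN/CH2(OMe)2/aq. Na2B4O7 buffer, 0 °C
Reagents that add atoms: potassium peroxymonosulfate KHSO5, [K+].[O-]S(=O)(=O)OO
Why: Shi epoxidation by the chiral dioxirane attacks only the electron-rich trisubstituted alkene (the enoate and the terminal alkene are far less reactive), and this ketone enantiomer should deliver oxygen through the spiro transition state to give the (S)-epoxide.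

Step 5
Reactants: 8 methyl (2Z)-5-[(2S)-3,3-dimethyloxiran-2-yl]-3-methyl-2-(prop-2-en-1-yl)pent-2-enoate
Product: 9 (2Z)-5-[(2S)-3,3-dimethyloxiran-2-yl]-3-methyl-2-(prop-2-en-1-yl)pent-2-en-1-ol
Conditions: i-Bu2AlH (2.5 equiv), CH2Cl2, −78 °C; aq. KNaC4H4O6 work-up
Reagents that add atoms: none
Why: Hydride reduction of the conjugated ester at low temperature gives the allylic alcohol without touching the trisubstituted epoxide or the alkene geometry.

Step 6
Reactants: 9 (2Z)-5-[(2S)-3,3-dimethyloxiran-2-yl]-3-methyl-2-(prop-2-en-1-yl)pent-2-en-1-ol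
Product: 10 (2Z)-5-[(2S)-3,3-dimethyloxiran-2-yl]-3-methyl-2-(prop-2-en-1-yl)pent-2-en-1-yl acetate
Conditions: Ac2O, pyridine, DMAP (cat.), CH2Cl2, 0 °C
Reagents that add atoms: acetic anhydride, CC(=O)OC(C)=O
Why: Acylation of the primary allylic alcohol installs the acetate that later captures the ring-B cation and ends as the acetate of the target.

Step 7
Reactants: 10 (2Z)-5-[(2S)-3,3-dimethyloxiran-2-yl]-3-methyl-2-(prop-2-en-1-yl)pent-2-en-1-yl acetate
Product: 11 (2Z,6R)-6-bromo-7-hydroxy-3,7-dimethyl-2-(prop-2-en-1-yl)oct-2-en-1-yl acetate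
Conditions: Li2NiBr4, THF, 0 °C → rt
Reagents that add atoms: dilithium tetrabromonickelate Li2NiBr4, [Li+].[Li+].[Ni+2].[Br-].[Br-].[Br-].[Br-]
Why: Soft bromide opens the epoxide by SN2 attack at the less hindered secondary carbon with inversion, which turns the (S)-epoxide into the (R)-bromide next to a tertiary alcohol.

Step 8
Reactants: 11 (2Z,6R)-6-bromo-7-hydroxy-3,7-dimethyl-2-(prop-2-en-1-yl)oct-2-en-1-yl acetate
Product: 12 (2Z,6R)-6-bromo-3,7-dimethyl-2-(prop-2-en-1-yl)-7-(trifluoroacetoxy)oct-2-en-1-yl acetate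
Conditions: (CF3CO)2O, pyridine, CH2Cl2, −20 → 0 °C
Reagents that add atoms: trifluoroacetic anhydride, O=C(OC(=O)C(F)(F)F)C(F)(F)F
Why: Trifluoroacetylation turns the tertiary alcohol into a nucleofuge that can ionise in a non-nucleophilic ionising solvent, while the primary acetate and the bromine-bearing stereocentre stay untouched.

Step 9
Reactants: 12 (2Z,6R)-6-bromo-3,7-dimethyl-2-(prop-2-en-1-yl)-7-(trifluoroacetoxy)oct-2-en-1-yl acetate
Product: 14 (1R,2R,4R)-4-bromo-2-(hydroxymethyl)-1,3,3-trimethyl-2-(prop-2-en-1-yl)cyclohexyl acetate, via acetoxonium ion 13 (not isolated)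
Conditions: (CF3)2CHOH (0.01 M), 2,6-di-tert-butylpyridine, 25 → 40 °C; then aq. NaH2PO4/Na2HPO4 buffer (pH 7), 0 °C
Reagents that add atoms: water, O
Why: Ionisation of the tertiary trifluoroacetate with anchimeric assistance by bromine should give a configurationally defined bromonium ion that triggers a chair cation–olefin (bromonium polyene) cyclisation, in which the tetrasubstituted alkene attacks anti to bromine (Br equatorial, C8 retained), the acetate carbonyl captures the tertiary cation anti to the new C–C bond as a cis-fused 1,3-dioxan-2-ylium ion (this fixes C11 and, through the Z geometry, C6 with the CH2O arm cis to the C11 oxygen), and buffered hydrolysis opens the ion to the ester of the more hindered oxygen, as cyclic orthoesters do.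

Step 10
Reactants: 14 (1R,2R,4R)-4-bromo-2-(hydroxymethyl)-1,3,3-trimethyl-2-(prop-2-en-1-yl)cyclohexyl acetate
Product: 15 (1R,2R,4R)-4-bromo-1,3,3-trimethyl-2-(prop-2-en-1-yl)-2-{[(triethylsilyl)oxy]methyl}cyclohexyl acetate
Conditions: Et3SiCl, imidazole, CH2Cl2, 0 °C
Reagents that add atoms: chlorotriethylsilane, CC[Si](Cl)(CC)CC
Why: Prompt silylation of the primary alcohol blocks acetyl migration and lactol formation during the elaboration of the allyl arm.

Step 11
Reactants: 15 (1R,2R,4R)-4-bromo-1,3,3-trimethyl-2-(prop-2-en-1-yl)-2-{[(triethylsilyl)oxy]methyl}cyclohexyl acetate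
Product: 17 (1R,2R,4R)-4-bromo-1,3,3-trimethyl-2-(2-oxoethyl)-2-{[(triethylsilyl)oxy]methyl}cyclohexyl acetate, via ozonide 16 (not isolated)
Conditions: O3, CH2Cl2, −78 °C; then PPh3, −78 °C → rt
Reagents that add atoms: ozone, [O-][O+]=O
Why: Ozonolysis with reductive work-up cleaves the only alkene of 15 and leaves the aldehyde that becomes C4.

Step 12
Reactants: 17 (1R,2R,4R)-4-bromo-1,3,3-trimethyl-2-(2-oxoethyl)-2-{[(triethylsilyl)oxy]methyl}cyclohexyl acetate; 18 isopropenylmagnesium bromide
Product: 19 (1R,2R,4R)-4-bromo-2-(2-hydroxy-3-methylbut-3-en-1-yl)-1,3,3-trimethyl-2-{[(triethylsilyl)oxy]methyl}cyclohexyl acetate (both carbinol epimers)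
Conditions: THF, −78 °C; then H2O
Reagents that add atoms: none
Why: Grignard addition to the unhindered aldehyde at −78 °C is much faster than attack on the crowded tertiary acetate, and the uncontrolled carbinol centre is reset in steps 13 and 14.

Step 13
Reactants: 19 (1R,2R,4R)-4-bromo-2-(2-hydroxy-3-methylbut-3-en-1-yl)-1,3,3-trimethyl-2-{[(triethylsilyl)oxy]methyl}cyclohexyl acetate
Product: 20 (1R,2R,4R)-4-bromo-1,3,3-trimethyl-2-(3-methyl-2-oxobut-3-en-1-yl)-2-{[(triethylsilyl)oxy]methyl}cyclohexyl acetate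
Conditions: Dess–Martin periodinane, NaHCO3, CH2Cl2, 0 °C → rt
Reagents that add atoms: none
Why: Dess–Martin oxidation converts both epimeric allylic alcohols into a single enone under buffered, mild conditions.

Step 14
Reactants: 20 (1R,2R,4R)-4-bromo-1,3,3-trimethyl-2-(3-methyl-2-oxobut-3-en-1-yl)-2-{[(triethylsilyl)oxy]methyl}cyclohexyl acetate
Product: 21 (1R,2R,4R)-4-bromo-2-[(2R)-2-hydroxy-3-methylbut-3-en-1-yl]-1,3,3-trimethyl-2-{[(triethylsilyl)oxy]methyl}cyclohexyl acetate
Conditions: (S)-2-methyl-CBS-oxazaborolidine (0.3 equiv), catecholborane, toluene, −78 °C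
Reagents that add atoms: none
Why: Corey–Bakshi–Shibata reduction is reagent-controlled: with the (S)-oxazaborolidine the α-branched isopropenyl group should act as the large substituent, so hydride delivery gives the (R)-allylic alcohol (future C4).

Step 15
Reactants: 21 (1R,2R,4R)-4-bromo-2-[(2R)-2-hydroxy-3-methylbut-3-en-1-yl]-1,3,3-trimethyl-2-{[(triethylsilyl)oxy]methyl}cyclohexyl acetate
Product: 22 (1R,2R,4R)-4-bromo-2-{(2R)-2-[(tert-butyldimethylsilyl)oxy]-3-methylbut-3-en-1-yl}-1,3,3-trimethyl-2-{[(triethylsilyl)oxy]methyl}cyclohexyl acetate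
Conditions: t-BuMe2SiOTf, 2,6-lutidine, CH2Cl2, −78 °C
Reagents that add atoms: tert-butyldimethylsilyl trifluoromethanesulfonate, CC(C)(C)[Si](C)(C)OS(=O)(=O)C(F)(F)F
Why: The silyl triflate with a hindered base silylates the secondary allylic alcohol at −78 °C without disturbing the primary triethylsilyl ether or the acetate.

Step 16
Reactants: 22 (1R,2R,4R)-4-bromo-2-{(2R)-2-[(tert-butyldimethylsilyl)oxy]-3-methylbut-3-en-1-yl}-1,3,3-trimethyl-2-{[(triethylsilyl)oxy]methyl}cyclohexyl acetate
Product: 23 (1R,2S,4R)-4-bromo-2-{(2R)-2-[(tert-butyldimethylsilyl)oxy]-3-methylbut-3-en-1-yl}-2-formyl-1,3,3-trimethylcyclohexyl acetate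
Conditions: (COCl)2, DMSO, CH2Cl2, −78 → −30 °C; then Et3N, −78 °C → rt
Reagents that add atoms: none
Why: Under Swern conditions a primary triethylsilyl ether is cleaved and oxidised directly to the aldehyde while the secondary tert-butyldimethylsilyl ether survives, so the hydroxy acetate that is prone to acetyl migration is never set free.

Step 17
Reactants: 23 (1R,2S,4R)-4-bromo-2-{(2R)-2-[(tert-butyldimethylsilyl)oxy]-3-methylbut-3-en-1-yl}-2-formyl-1,3,3-trimethylcyclohexyl acetate
Product: 24 (1R,3S,4R,6R,8R,11R)-8-bromo-4-[(tert-butyldimethylsilyl)oxy]-3-chloro-1-hydroxy-3,7,7,11-tetramethylspiro[5.5]undecan-11-yl acetate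
Conditions: TiCl4 (1.5 equiv), CH2Cl2, −78 °C; then H2O
Reagents that add atoms: titanium tetrachloride, Cl[Ti](Cl)(Cl)Cl
Why: TiCl4 activates the aldehyde of 23, the CH2 terminus (C2) of the 1,1-disubstituted alkene adds to the carbonyl carbon C1, and the tertiary C3 cation takes chloride from the titanium alkoxide just created on the same face; this is a chloro-Prins (halo-Prins) carbocyclisation, the known Lewis-acid closure of δ,ε-unsaturated aldehydes to cis-3-chlorocyclohexanols. Ring A closes through a chair, 6-endo with respect to the alkene (Markovnikov, carbonyl oxygen exocyclic). C1 is controlled by the spiro carbon C6: the titanium-bound oxygen goes axial, anti to the bulky C7 and syn to the C11 acetate oxygen with which it can chelate, and the C5 tether then allows attack on one carbonyl face only. C3 is controlled by C1, since syn-axial chloride transfer from O–Ti puts chlorine cis to the C1 oxygen and the methyl group equatorial. The chair is fixed by the (4R)-silyloxy group, which is cis to C11 on ring A and equatorial only in this chair. The step needs chloride capture to beat 1,2-hydride shift from C4 and proton loss; the proximity of the Ti–Cl bond, the low temperature and the bulky, weakly donating silyl ether are meant to secure this.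

Step 18
Reactants: 24 (1R,3S,4R,6R,8R,11R)-8-bromo-4-[(tert-butyldimethylsilyl)oxy]-3-chloro-1-hydroxy-3,7,7,11-tetramethylspiro[5.5]undecan-11-yl acetate
Product: 25 (1R,3S,4R,6R,8R,11R)-8-bromo-4-[(tert-butyldimethylsilyl)oxy]-3-chloro-11-hydroxy-3,7,7,11-tetramethylspiro[5.5]undecan-1-yl acetate
Conditions: NaH (0.3 equiv), THF, 0 °C → rt
Reagents that add atoms: none
Why: Catalytic alkoxide effects an intramolecular 1,3 O-to-O acyl migration through a six-membered tetrahedral intermediate (the C1 and C11 oxygens are syn), driven by relief of strain in the crowded tertiary acetate.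

Step 19
Reactants: 25 (1R,3S,4R,6R,8R,11R)-8-bromo-4-[(tert-butyldimethylsilyl)oxy]-3-chloro-11-hydroxy-3,7,7,11-tetramethylspiro[5.5]undecan-1-yl acetate
Product: 26 (1R,3S,4R,6R,8R,11R)-8-bromo-3-chloro-4,11-dihydroxy-3,7,7,11-tetramethylspiro[5.5]undecan-1-yl acetate
Conditions: Bu4NF, AcOH, THF, 0 °C → rt
Reagents that add atoms: none
Why: Fluoride cleaves the silyl ether, and buffering with acetic acid prevents base-induced acetyl scrambling or loss of HCl.

Step 20
Reactants: 26 (1R,3S,4R,6R,8R,11R)-8-bromo-3-chloro-4,11-dihydroxy-3,7,7,11-tetramethylspiro[5.5]undecan-1-yl acetate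
Product: 28 (1R,3S,4S,6R,8R,11R)-4,8-dibromo-3-chloro-11-hydroxy-3,7,7,11-tetramethylspiro[5.5]undecan-1-yl acetate, via C4 triflate 27 (not isolated)
Conditions: Tf2O, pyridine, CH2Cl2, −30 → 0 °C; then Bu4NBr, toluene, rt → 40 °C
Reagents that add atoms: tetrabutylammonium bromide, CCCC[N+](CCCC)(CCCC)CCCC.[Br-]
Why: The secondary C4 alcohol is triflated selectively (the tertiary C11 alcohol is inert) and bromide displaces the triflate by SN2 with inversion, ionisation being retarded by the electron-withdrawing chlorine on C3, which gives the (4S)-bromide trans to chlorine.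

**Compound list**

1 | methyl acetoacetate | COC(=O)CC(C)=O | starting material
2 | allyl bromide | C=CCBr | starting material
3 | methyl 2-acetylpent-4-enoate (racemic) | COC(=O)C(CC=C)C(C)=O | intermediate
4 | methyl (2Z)-2-(prop-2-en-1-yl)-3-{[(trifluoromethyl)sulfonyl]oxy}but-2-enoate | C/C(OS(=O)(=O)C(F)(F)F)=C(\CC=C)C(=O)OC | intermediate
5 | 5-bromo-2-methylpent-2-ene | CC(C)=CCCBr | starting material
6 | (4-methylpent-3-en-1-yl)magnesium bromide | CC(C)=CCC[Mg]Br | intermediate
7 | methyl (2Z)-3,7-dimethyl-2-(prop-2-en-1-yl)octa-2,6-dienoate | CC(C)=CCC/C(C)=C(/CC=C)C(=O)OC | intermediate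
8 | methyl (2Z)-5-[(2S)-3,3-dimethyloxiran-2-yl]-3-methyl-2-(prop-2-en-1-yl)pent-2-enoate | CC1(C)O[C@H]1CC/C(C)=C(/CC=C)C(=O)OC | intermediate
9 | (2Z)-5-[(2S)-3,3-dimethyloxiran-2-yl]-3-methyl-2-(prop-2-en-1-yl)pent-2-en-1-ol | CC1(C)O[C@H]1CC/C(C)=C(/CC=C)CO | intermediate
10 | (2Z)-5-[(2S)-3,3-dimethyloxiran-2-yl]-3-methyl-2-(prop-2-en-1-yl)pent-2-en-1-yl acetate | CC1(C)O[C@H]1CC/C(C)=C(/CC=C)COC(C)=O | intermediate
11 | (2Z,6R)-6-bromo-7-hydroxy-3,7-dimethyl-2-(prop-2-en-1-yl)oct-2-en-1-yl acetate | CC(C)(O)[C@H](Br)CC/C(C)=C(/CC=C)COC(C)=O | intermediate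
12 | (2Z,6R)-6-bromo-3,7-dimethyl-2-(prop-2-en-1-yl)-7-(trifluoroacetoxy)oct-2-en-1-yl acetate | CC(C)(OC(=O)C(F)(F)F)[C@H](Br)CC/C(C)=C(/CC=C)COC(C)=O | intermediate
13 | acetoxonium ion (2-methyl-1,3-dioxan-2-ylium, cis-fused to ring B across C6–C11; allyl on C6, Br on C8), trifluoroacetate salt | CC1=[O+]C[C@@]2(CC=C)C(C)(C)[C@H](Br)CC[C@@]2(C)O1.[O-]C(=O)C(F)(F)F | intermediate
14 | (1R,2R,4R)-4-bromo-2-(hydroxymethyl)-1,3,3-trimethyl-2-(prop-2-en-1-yl)cyclohexyl acetate | OC[C@@]1(CC=C)C(C)(C)[C@H](Br)CC[C@@]1(C)OC(C)=O | intermediate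
15 | (1R,2R,4R)-4-bromo-1,3,3-trimethyl-2-(prop-2-en-1-yl)-2-{[(triethylsilyl)oxy]methyl}cyclohexyl acetate | CC[Si](CC)(CC)OC[C@@]1(CC=C)C(C)(C)[C@H](Br)CC[C@@]1(C)OC(C)=O | intermediate
16 | secondary ozonide of 15 (1,2,4-trioxolan-3-ylmethyl arm, mixture at the ozonide carbon) | CC[Si](CC)(CC)OC[C@@]1(CC2OCOO2)C(C)(C)[C@H](Br)CC[C@@]1(C)OC(C)=O | intermediate
17 | (1R,2R,4R)-4-bromo-1,3,3-trimethyl-2-(2-oxoethyl)-2-{[(triethylsilyl)oxy]methyl}cyclohexyl acetate | CC[Si](CC)(CC)OC[C@@]1(CC=O)C(C)(C)[C@H](Br)CC[C@@]1(C)OC(C)=O | intermediate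
18 | isopropenylmagnesium bromide | CC(=C)[Mg]Br | starting material
19 | (1R,2R,4R)-4-bromo-2-(2-hydroxy-3-methylbut-3-en-1-yl)-1,3,3-trimethyl-2-{[(triethylsilyl)oxy]methyl}cyclohexyl acetate (both carbinol epimers) | CC[Si](CC)(CC)OC[C@@]1(CC(O)C(C)=C)C(C)(C)[C@H](Br)CC[C@@]1(C)OC(C)=O | intermediate
20 | (1R,2R,4R)-4-bromo-1,3,3-trimethyl-2-(3-methyl-2-oxobut-3-en-1-yl)-2-{[(triethylsilyl)oxy]methyl}cyclohexyl acetate | CC[Si](CC)(CC)OC[C@@]1(CC(=O)C(C)=C)C(C)(C)[C@H](Br)CC[C@@]1(C)OC(C)=O | intermediate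
21 | (1R,2R,4R)-4-bromo-2-[(2R)-2-hydroxy-3-methylbut-3-en-1-yl]-1,3,3-trimethyl-2-{[(triethylsilyl)oxy]methyl}cyclohexyl acetate | CC[Si](CC)(CC)OC[C@@]1(C[C@@H](O)C(C)=C)C(C)(C)[C@H](Br)CC[C@@]1(C)OC(C)=O | intermediate
22 | (1R,2R,4R)-4-bromo-2-{(2R)-2-[(tert-butyldimethylsilyl)oxy]-3-methylbut-3-en-1-yl}-1,3,3-trimethyl-2-{[(triethylsilyl)oxy]methyl}cyclohexyl acetate | CC[Si](CC)(CC)OC[C@@]1(C[C@@H](O[Si](C)(C)C(C)(C)C)C(C)=C)C(C)(C)[C@H](Br)CC[C@@]1(C)OC(C)=O | intermediate
23 | (1R,2S,4R)-4-bromo-2-{(2R)-2-[(tert-butyldimethylsilyl)oxy]-3-methylbut-3-en-1-yl}-2-formyl-1,3,3-trimethylcyclohexyl acetate | O=C[C@@]1(C[C@@H](O[Si](C)(C)C(C)(C)C)C(C)=C)C(C)(C)[C@H](Br)CC[C@@]1(C)OC(C)=O | intermediate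
24 | (1R,3S,4R,6R,8R,11R)-8-bromo-4-[(tert-butyldimethylsilyl)oxy]-3-chloro-1-hydroxy-3,7,7,11-tetramethylspiro[5.5]undecan-11-yl acetate | O[C@@H]1C[C@](C)(Cl)[C@H](O[Si](C)(C)C(C)(C)C)C[C@@]12C(C)(C)[C@H](Br)CC[C@@]2(C)OC(C)=O | intermediate
25 | (1R,3S,4R,6R,8R,11R)-8-bromo-4-[(tert-butyldimethylsilyl)oxy]-3-chloro-11-hydroxy-3,7,7,11-tetramethylspiro[5.5]undecan-1-yl acetate | CC(=O)O[C@@H]1C[C@](C)(Cl)[C@H](O[Si](C)(C)C(C)(C)C)C[C@@]12C(C)(C)[C@H](Br)CC[C@@]2(C)O | intermediate
26 | (1R,3S,4R,6R,8R,11R)-8-bromo-3-chloro-4,11-dihydroxy-3,7,7,11-tetramethylspiro[5.5]undecan-1-yl acetate | CC(=O)O[C@@H]1C[C@](C)(Cl)[C@H](O)C[C@@]12C(C)(C)[C@H](Br)CC[C@@]2(C)O | intermediate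
27 | (1R,3S,4R,6R,8R,11R)-8-bromo-3-chloro-11-hydroxy-3,7,7,11-tetramethyl-4-{[(trifluoromethyl)sulfonyl]oxy}spiro[5.5]undecan-1-yl acetate | CC(=O)O[C@@H]1C[C@](C)(Cl)[C@H](OS(=O)(=O)C(F)(F)F)C[C@@]12C(C)(C)[C@H](Br)CC[C@@]2(C)O | intermediate
28 | (1R,3S,4S,6R,8R,11R)-4,8-dibromo-3-chloro-11-hydroxy-3,7,7,11-tetramethylspiro[5.5]undecan-1-yl acetate | CC(=O)O[C@@H]1C[C@](C)(Cl)[C@@H](Br)C[C@@]12C(C)(C)[C@H](Br)CC[C@@]2(C)O | target

**Step count.** Total: 20 steps. Longest linear sequence: 20 steps, from methyl acetoacetate 1.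

**Steps most likely to fail**

1. Step 17 (key step). The tertiary cation next to the silyloxy-bearing carbon may undergo a 1,2-hydride shift from C4 (semipinacol-type collapse to a ketone) or lose a proton faster than it is chlorinated, and the silyl ether may be cleaved by the Lewis acid. Fallback: starting from 23, a Me2AlCl-promoted intramolecular carbonyl–ene reaction (CH2Cl2, −78 °C) passes the allylic hydrogen to oxygen in a concerted way. Through the same chair it should give (1R,4R,6R,8R,11R)-8-bromo-4-[(tert-butyldimethylsilyl)oxy]-1-hydroxy-7,7,11-trimethyl-3-methylidenespiro[5.5]undecan-11-yl acetate F1. Markovnikov hydrochlorination of its 1,1-disubstituted alkene by hydrogen-atom transfer (Co(BF4)2·6H2O, salen-type ligand, PhSiH3, TsCl, EtOH, rt) then installs the tertiary chloride through a radical, not a cation. This returns to the route at 24; C3 epimers, if both form, would be separated there.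

2. Step 20. Backside attack at C4 is hindered by the fully substituted C3, so substitution may be slow and lose to elimination toward C5 or to a 1,2-shift after ionisation of the triflate. Fallback: starting from 26, the sulfonate is given up and the alcohol is converted directly by Appel deoxybromination (CBr4, P(n-C8H17)3, toluene, 70 °C). Bromide attacks within the alkoxyphosphonium ion pair with inversion, which leads straight to 28. This fallback makes no compound outside the list (F0).

3. Step 9. Ionisation may be slow, bromonium transfer between alkenes may erode the enantiomeric purity, or proton loss from the tertiary cation may compete with acetate capture. Fallback: starting from 7, i-Bu2AlH reduction gives (2Z)-3,7-dimethyl-2-(prop-2-en-1-yl)octa-2,6-dien-1-ol F2, and acetylation gives (2Z)-3,7-dimethyl-2-(prop-2-en-1-yl)octa-2,6-dien-1-yl acetate F3. A catalytic enantioselective bromonium polyene cyclisation (chiral BINOL-derived thiophosphoramide Lewis base, 1,3-dibromo-5,5-dimethylhydantoin, toluene, −78 °C) proceeds through the cation of 13, and the same buffered hydrolysis returns to the route at 14. Here the catalyst, not a stored stereocentre, sets the absolute configuration.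

**Further compounds**

F1 | step 17 | (1R,4R,6R,8R,11R)-8-bromo-4-[(tert-butyldimethylsilyl)oxy]-1-hydroxy-7,7,11-trimethyl-3-methylidenespiro[5.5]undecan-11-yl acetate | O[C@@H]1CC(=C)[C@H](O[Si](C)(C)C(C)(C)C)C[C@@]12C(C)(C)[C@H](Br)CC[C@@]2(C)OC(C)=O
F0 | step 20 | none | none
F2 | step 9 | (2Z)-3,7-dimethyl-2-(prop-2-en-1-yl)octa-2,6-dien-1-ol | CC(C)=CCC/C(C)=C(/CC=C)CO
F3 | step 9 | (2Z)-3,7-dimethyl-2-(prop-2-en-1-yl)octa-2,6-dien-1-yl acetate | CC(C)=CCC/C(C)=C(/CC=C)COC(C)=O
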